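The cyclohexanetrione ring is disconnected at the bond between the benzoyl-bearing ring carbon and the neighbouring enol carbon that lies next to the prenyl-bearing carbon. The benzoyl-bearing carbon sits between two ring carbonyl carbons, so it is the twice-acylated methyl group of acetophenone; the other five ring carbons, with all three allylic side chains, are a 2,2,4-trialkylated 3-oxoglutarate. In one operation the acetophenone enolate is acylated by the ester on the quaternary carbon and the resulting 1,3-diketone closes the six-membered ring by Claisen attack on the second ester. The precursor is an acyclic diester whose only lasting stereocentre is set by asymmetric phase-transfer geranylation.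

Key step: step 3

Assumption: the route is written for whichever antipode of the phase-transfer catalyst gives the (R) configuration of 6, and the sense would be checked in the first run; β-dicarbonyl compounds are drawn as keto forms and their enolisable CH centres are left undefined.

Step 1
Reactants: 1 dimethyl 3-oxopentanedioate; 2 prenyl bromide (1-bromo-3-methylbut-2-ene)
Product: 4 dimethyl 2,4-bis(3-methylbut-2-en-1-yl)-3-oxopentanedioate, via monoprenyl diester 3 (not isolated)
Conditions: NaH (1.05 equiv), THF, 0 °C, then 2 (1.0 equiv), 0 °C to rt; recooled to 0 °C, NaH (1.05 equiv), then a second portion of 2 (1.05 equiv), 0 °C to rt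
Reagents that add atoms: prenyl bromide (second equivalent of 2), CC(C)=CCBr
Why: Twofold enolate C-alkylation of a 1,3-acetonedicarboxylate (acetoacetic-ester-type alkylation) that consumes two equivalents of 2 in all, in which the unsubstituted methylene of monoprenyl diester 3 is the more acidic and less hindered site, so the second prenyl group should enter at the other α-carbon and give the symmetrical 2,4-pattern; both CH centres are enolisable and need no control.

Step 2
Reactants: 4 dimethyl 2,4-bis(3-methylbut-2-en-1-yl)-3-oxopentanedioate; 5 geranyl bromide ((2E)-1-bromo-3,7-dimethylocta-2,6-diene)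
Product: 6 dimethyl (2R)-2-[(2E)-3,7-dimethylocta-2,6-dien-1-yl]-2,4-bis(3-methylbut-2-en-1-yl)-3-oxopentanedioate (mixture of epimers at the enolisable C4)
Conditions: 4 (1.3 equiv), 5 (1.0 equiv), homochiral spiro bis(binaphthyl)ammonium bromide of the required handedness bearing 3,4,5-trifluorophenyl groups at the 3,3' positions (2 mol%), Cs2CO3 (solid), toluene, −20 °C
Reagents that add atoms: none
Why: Asymmetric phase-transfer C-alkylation of an α-substituted β-keto ester, in which the tight ion pair of the enolate with the chiral ammonium cation should expose one enolate face to SN2 attack on the primary allylic bromide (E geometry kept) and so set the quaternary stereocentre, while the symmetry of 4 makes both α-carbons constitutionally equivalent and the excess of 4 suppresses a second alkylation.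

Step 3
Reactants: 6 dimethyl (2R)-2-geranyl-2,4-diprenyl-3-oxopentanedioate; 7 acetophenone
Product: 9 kolanone, via triketo ester 8 (not isolated)
Conditions: 6, NaN(SiMe3)2 (1.05 equiv), THF, −78 °C; added to the sodium enolate of 7 [7 (1.3 equiv), NaN(SiMe3)2 (2.4 equiv)], −78 to 45 °C; then MeOH, 50 °C; cold 0.5 M HCl
Reagents that add atoms: none
Why: The first equivalent of base turns the prenylated CH of 6 into a keto ester enolate, which masks the ketone and the ester next to it, so the sodium enolate of 7 can only be acylated by the non-enolisable ester on the quaternary carbon (crossed Claisen condensation) and the dienolate of triketo ester 8 results. Methanol then reversibly re-protonates the more basic keto ester enolate, and the carbon of the remaining 1,3-diketonate attacks the freed ester carbonyl with loss of methoxide, forming the ring bond between the benzoyl-bearing carbon and the enol carbon beside the prenylated carbon (Dieckmann-type Claisen cyclisation). The closest known reaction types are the one-pot Claisen–Dieckmann condensation of methyl ketones with diesters to 2-acyl cyclic 1,3-diones and the biomimetic Claisen cyclisation of 3,5,7-triketo esters to acylphloroglucinols. The six-membered carbocycle closes in a 6-(enolendo)-exo-trig mode, helped by the gem-dialkyl effect of the quaternary carbon. No stereocentre is formed: the quaternary centre cannot enolise and is carried through unchanged, and the labile prenylated CH becomes an sp2 enol carbon. The step needs the right order of the two acylations (secured by the enolate mask), C- over O-acylation and Claisen over aldol closure (both secured by the reversibility of the alternatives and by the strongly acidic cyclic tricarbonyl product, which is withdrawn as its enolate).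

Compound list
1 | dimethyl 3-oxopentanedioate (dimethyl 1,3-acetonedicarboxylate) | COC(=O)CC(=O)CC(=O)OC | starting material
2 | prenyl bromide (1-bromo-3-methylbut-2-ene) | CC(C)=CCBr | starting material
3 | dimethyl 2-(3-methylbut-2-en-1-yl)-3-oxopentanedioate (monoprenyl diester, not isolated) | COC(=O)CC(=O)C(CC=C(C)C)C(=O)OC | intermediate
4 | dimethyl 2,4-bis(3-methylbut-2-en-1-yl)-3-oxopentanedioate (interconverting diastereomers) | COC(=O)C(CC=C(C)C)C(=O)C(CC=C(C)C)C(=O)OC | intermediate
5 | geranyl bromide ((2E)-1-bromo-3,7-dimethylocta-2,6-diene) | CC(C)=CCC/C(C)=C/CBr | starting material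
6 | dimethyl (2R)-2-[(2E)-3,7-dimethylocta-2,6-dien-1-yl]-2,4-bis(3-methylbut-2-en-1-yl)-3-oxopentanedioate (C4 epimers) | CC(C)=CCC/C(C)=C/C[C@](C(=O)OC)(CC=C(C)C)C(=O)C(CC=C(C)C)C(=O)OC | intermediate
7 | acetophenone | CC(=O)c1ccccc1 | starting material
8 | methyl (4S)-4-[(2E)-3,7-dimethylocta-2,6-dien-1-yl]-2,4-bis(3-methylbut-2-en-1-yl)-3,5,7-trioxo-7-phenylheptanoate (C2 epimers; present in the flask as its disodium dienolate, not isolated) | CC(C)=CCC/C(C)=C/C[C@](C(=O)CC(=O)c1ccccc1)(CC=C(C)C)C(=O)C(CC=C(C)C)C(=O)OC | intermediate
9 | kolanone, (4R)-2-benzoyl-4-[(2E)-3,7-dimethylocta-2,6-dien-1-yl]-4,6-bis(3-methylbut-2-en-1-yl)cyclohexane-1,3,5-trione, drawn as its dienol tautomer | CC(C)=CCC/C(C)=C/C[C@]1(CC=C(C)C)C(=O)C(CC=C(C)C)=C(O)/C(=C(\O)c2ccccc2)C1=O | target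

Total step count: 3. Longest linear sequence: 3 steps.

Steps most likely to fail

Step 3. The neopentyl-type ester may resist intermolecular acylation of the sodium enolate, the dienolate of 8 may stall before ring closure, or methoxide may cleave the re-protonated keto ester by retro-Claisen reaction. The fallback sets out from 6 and comes back to the route at 8, which is then isolated and closed to 9. Acetophenone 7 is condensed with cyclohexylamine to N-(1-phenylethylidene)cyclohexanamine F1. Its lithium aza-enolate (LiN(iPr)2, THF), a stronger and slimmer carbon nucleophile than the ketone enolate, is acylated by the lithium enolate of 6 (LiN(SiMe3)2, 1 equiv) at the ester on the quaternary carbon to give the β-enaminone methyl (6Z)-7-(cyclohexylamino)-4-geranyl-2,4-diprenyl-3,5-dioxo-7-phenylhept-6-enoate F2. Buffered aqueous acetic acid should hydrolyse F2 to triketo ester 8. The ring is then closed with DBU in toluene at 60 °C, where only the 1,3-diketone is deprotonated and no alkoxide is present, to give 9.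

Step 2. Facial selectivity may be poor because the acyclic enolate can adopt several conformations within the ion pair and the neighbouring labile CH centre can give matched and mismatched pairs; a second alkylation at the remaining CH may also occur. The fallback sets out from 4 and comes back at 9, giving up catalyst control in favour of resolution. Geranylation of 4 with 5 under achiral conditions (K2CO3, acetone) should give racemic dimethyl 2-geranyl-2,4-diprenyl-3-oxopentanedioate F3. The annulation of step 3 with 7 then proceeds through the racemic triketo ester F4 to racemic kolanone F5. F5 is resolved by preparative supercritical-fluid chromatography on a polysaccharide chiral stationary phase to give 9.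

Step 1. The alkylation may scatter regiochemically (geminal 2,2-dialkylation, O-alkylation, trialkylation). The fallback sets out from 2 and comes back at 4 by a convergent decarboxylative Claisen condensation in which each prenyl group is already in place. Dimethyl malonate is alkylated with 2 (NaH, THF) to dimethyl 2-(3-methylbut-2-en-1-yl)propanedioate F6. Half-saponification (KOH, 1 equiv, MeOH) gives 2-(methoxycarbonyl)-5-methylhex-4-enoic acid F7. One portion of F7 is activated with 1,1'-carbonyldiimidazole to methyl 2-(1H-imidazole-1-carbonyl)-5-methylhex-4-enoate F8, and another portion is converted with Mg(OEt)2 into magnesium bis[2-(methoxycarbonyl)-5-methylhex-4-enoate] F9. F8 and F9 are combined in THF, where C-acylation and loss of carbon dioxide should give 4.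

Further compounds
F1 | step 3 | N-(1-phenylethylidene)cyclohexanamine | CC(=NC1CCCCC1)c1ccccc1
F2 | step 3 | methyl (6Z)-7-(cyclohexylamino)-4-[(2E)-3,7-dimethylocta-2,6-dien-1-yl]-2,4-bis(3-methylbut-2-en-1-yl)-3,5-dioxo-7-phenylhept-6-enoate (quaternary centre as in 6) | CC(C)=CCC/C(C)=C/C[C@](C(=O)/C=C(\NC1CCCCC1)c1ccccc1)(CC=C(C)C)C(=O)C(CC=C(C)C)C(=O)OC
F3 | step 2 | racemic dimethyl 2-[(2E)-3,7-dimethylocta-2,6-dien-1-yl]-2,4-bis(3-methylbut-2-en-1-yl)-3-oxopentanedioate | CC(C)=CCC/C(C)=C/CC(C(=O)OC)(CC=C(C)C)C(=O)C(CC=C(C)C)C(=O)OC
F4 | step 2 | racemic methyl 4-[(2E)-3,7-dimethylocta-2,6-dien-1-yl]-2,4-bis(3-methylbut-2-en-1-yl)-3,5,7-trioxo-7-phenylheptanoate | CC(C)=CCC/C(C)=C/CC(C(=O)CC(=O)c1ccccc1)(CC=C(C)C)C(=O)C(CC=C(C)C)C(=O)OC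
F5 | step 2 | racemic kolanone | CC(C)=CCC/C(C)=C/CC1(CC=C(C)C)C(=O)C(CC=C(C)C)=C(O)/C(=C(\O)c2ccccc2)C1=O
F6 | step 1 | dimethyl 2-(3-methylbut-2-en-1-yl)propanedioate | COC(=O)C(CC=C(C)C)C(=O)OC
F7 | step 1 | 2-(methoxycarbonyl)-5-methylhex-4-enoic acid | COC(=O)C(CC=C(C)C)C(=O)O
F8 | step 1 | methyl 2-(1H-imidazole-1-carbonyl)-5-methylhex-4-enoate | COC(=O)C(CC=C(C)C)C(=O)n1ccnc1
F9 | step 1 | magnesium bis[2-(methoxycarbonyl)-5-methylhex-4-enoate] | COC(=O)C(CC=C(C)C)C(=O)[O-].COC(=O)C(CC=C(C)C)C(=O)[O-].[Mg+2]
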